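The runs come from a simulation with constants of no real substance, and the scatter is random.

A small charge of free catalyst, 0.091 mol% on starting material, turns starting material and coupling partner into target over days. We compare blue and teal, which differ in c(starting material) and in time.

common to all: free catalyst 0.091 mol%

| charge | starting material | coupling partner | remark | time |
|---|---|---|---|---|
| autumn | 0.14 M | 0.90 equiv | run made earlier |  |
| dusk | 0.29 M | 0.90 equiv | run made earlier |  |
| summer | 0.59 M | 0.90 equiv | run made earlier |  |
| blue | 0.15 M | 0.900 equiv |  | 15 d |
| teal | 0.50 M | 0.900 equiv |  | 10 d |

- autumn (time / d: target / %, starting material / %): 0.417: 3.0, 97.6; 0.833: 5.1, 93.7; 2.00: 13.0, 86.9; 5.00: 29.6, 69.9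
- dusk (time / d: target / %, starting material / %): 0.625: 6.5, 92.4; 1.67: 18.7, 81.0; 3.00: 30.9, 69.4; 5.00: 45.6, 53.8
- summer (time / d: target / %, starting material / %): 0.417: 7.3, 92.3; 0.833: 14.2, 85.6; 2.00: 32.7, 67.8; 5.00: 65.8, 34.3

(scatter of a reading: 0.5 percentage points)

- the numbers in the tables scatter with a standard deviation of 0.5 percentage points
- where the amount of starting material changes, what is given in equivalents or mol% on it follows

* the flask that ends with the higher amount of target, in percent of the starting material charged, or "neither" when 2 percentage points or less lies between them (blue / teal / neither)
* final target, as a percentage of the starting material charged, in blue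
* final target, as a percentage of the starting material charged, in teal

We ask first where a flask stops. If each target takes one coupling partner, that partner is the limiting reagent at 0.900 equiv, and the target its charge allows is 90.0 %, our ceiling. Then we ask how fast the ceiling is approached. Our own reckoning lets the gap to the ceiling shrink by the same factor in equal times, with the factor read from the last reading of the nearest run. Autumn, with 29.6 % at 5.00 d, gives 62.8 % for blue. Summer, with 65.8 % at 5.00 d, gives 83.5 % for teal.

The forecast, noting that “the partner caps the yield at 90%”, puts teal ahead, with 85 % (78 % to 90 %) in teal and 66 % (59 % to 71 %) in blue. Our two figures are lower than these .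

The flasks give 65.6 % in blue and 84.3 % in teal, so teal ends higher and both forecast ranges hold.

    coupling partner + free catalyst → catalyst intermediate A (k = 0.0250 M⁻¹ s⁻¹)
    catalyst intermediate A ⇌ catalyst intermediate B (K = 1.00, k = 0.450 s⁻¹)
    catalyst intermediate C → free catalyst + target (k = 0.00500 s⁻¹)
    target → over-reaction product (k = 2.20 × 10⁻⁹ s⁻¹)
    2 catalyst intermediate A → spent catalyst (k = 0.00510 M⁻¹ s⁻¹)
    starting material + catalyst intermediate B → catalyst intermediate C (k = 0.0230 M⁻¹ s⁻¹)

Teal stands at 93.7 % of the ceiling, nearly all of it, and blue at 72.9 %. The main reason blue stands lower is its lower c(starting material): at teal's value, with blue's time held, blue reaches 89.5 % instead of 65.6 %. Spent catalyst stands at 17.4 % of the catalyst in teal, yet without that path teal gives 86.5 % rather than 84.3 %, which is a part of its gap. Blue with 0.36 mol% of free catalyst keeps the same equivalents of coupling partner, so its ceiling stays 90.0 %. That flask gives 89.7 %, with 0.014 % of the coupling partner left.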